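## Retrosynthetic overview

1. The target acid comes from global hydrolysis (aryl pivalate and methyl ester) of chromene ester **13**.
2. **13** comes from the key step: enantioselective Cu-catalysed addition of MeMgBr to C2 of 2-alkyl-benzopyrylium salt **12**. This dearomatises the pyrylium ring and sets the quaternary (R)-C2 centre directly.
3. **12** comes from acid cyclodehydration of the o-hydroxyenone **11**, which is made by Claisen–Schmidt condensation of salicylaldehyde **3** (from methylhydroquinone) with ketoester **10**.
4. **10** comes from Still–Gennari-type Z-selective HWE of aldehyde **6** (terminal-alkene cleavage product of geranylacetone) with phosphonate **9**.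
5. Ring order: the benzene ring is present from the start, the pyran ring closes as the benzopyrylium in step 8, and C2 becomes sp3 and stereodefined in step 9.

Assumptions:
- Geranylacetone is used as the (E)-isomer.
- Pivaloylation of methylhydroquinone occurs at the less hindered OH.
- The Josiphos antipode that gives (R)-**13** is the one chosen in the step 9 ligand screen.

## Route

**Step 1**
Reactants: **1** 2-methylbenzene-1,4-diol (methylhydroquinone)
Product: **2** 4-hydroxy-3-methylphenyl pivalate
Conditions: PivCl (1.0 equiv), Et3N, CH2Cl2, –20 °C → rt
Reagents that add atoms: pivaloyl chloride, CC(C)(C)C(=O)Cl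
Why: The less hindered OH (meta to Me) is acylated selectively (regioisomer removed by chromatography), which leaves the OH ortho to Me free and blocks the para-oxygen for later steps.

**Step 2**
Reactants: **2**
Product: **3** 3-formyl-4-hydroxy-5-methylphenyl pivalate (2-hydroxy-3-methyl-5-pivaloyloxybenzaldehyde)
Conditions: MgCl2, Et3N, (CH2O)n, MeCN, reflux
Reagents that add atoms: paraformaldehyde (formaldehyde), C=O
Why: Casnati–Skattebøl Mg-phenoxide-directed ortho-formylation can only occur at the single free ortho position, so regiochemistry is fixed; the hindered pivalate survives.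

**Step 3**
Reactants: **4** (E)-geranylacetone, (5E)-6,10-dimethylundeca-5,9-dien-2-one
Product: **5** (E)-epoxide: 9,10-epoxy-6,10-dimethylundec-5-en-2-one
Conditions: 1) NBS, THF/H2O, 0 °C; 2) K2CO3, MeOH, rt (one pot)
Reagents that add atoms: water, O
Why: Halohydrin formation is selective for the more accessible, more remote terminal trisubstituted alkene, and base closes the bromohydrin to the epoxide; the internal E-alkene and the ketone are untouched.

**Step 4**
Reactants: **5**
Product: **6** (E)-4-methyl-8-oxonon-4-enal
Conditions: H5IO6, THF/Et2O, 0 °C
Reagents that add atoms: none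
Why: Periodic acid opens the epoxide to the diol and cleaves it (Malaprade-type), giving the aldehyde and acetone; the E-alkene is retained.

**Step 5**
Reactants: **7** methyl P,P-bis(2,2,2-trifluoroethyl)phosphonoacetate; **8** 5-bromo-2-methylpent-2-ene
Product: **9** methyl 2-[bis(2,2,2-trifluoroethoxy)phosphoryl]-6-methylhept-5-enoate
Conditions: NaH, cat. NaI, THF/DMF, 0 °C → 50 °C
Reagents that add atoms: none
Why: Simple enolate C-alkylation of a stabilised phosphonate carbanion installs the homoprenyl group α to the ester.

**Step 6**
Reactants: **9**, **6**
Product: **10** methyl (2Z,6E)-6-methyl-2-(4-methylpent-3-en-1-yl)-10-oxoundeca-2,6-dienoate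
Conditions: KHMDS, 18-crown-6, THF, –78 °C
Reagents that add atoms: none
Why: A Still–Gennari-type HWE with the α-alkyl bis(trifluoroethyl) phosphonate gives the (Z)-trisubstituted acrylate, with the ester cis to the new CH2 chain, as needed in the target; the ketone is not attacked.

**Step 7**
Reactants: **3**, **10**
Product: **11** (E)-o-hydroxyenone (aryl–CH=CH–CO–chain)
Conditions: pyrrolidine (0.3 equiv), AcOH (0.3 equiv), MeOH, rt
Reagents that add atoms: none
Why: Amine-catalysed Claisen–Schmidt condensation occurs at the less hindered methyl side of the methyl ketone (pyrrolidine enamine), giving the linear (E)-enone rather than the branched isomer.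

**Step 8**
Reactants: **11**
Product: **12** 2-alkyl-8-methyl-6-pivaloyloxy-benzopyrylium tetrafluoroborate (alkyl = the full ester-bearing chain)
Conditions: HBF4·OEt2 (1.05 equiv), CH2Cl2, 0 °C, 15 min; concentrate, use crude
Reagents that add atoms: HBF4 (BF4⁻ stays as counter-anion, F[B-](F)(F)F)
Why: As in flavylium salt formation from 2-hydroxychalcones, the protonated enone isomerises, the phenol O closes onto the carbonyl carbon, and dehydration gives the aromatic 2-alkylbenzopyrylium, the planar prochiral cation for the key step.

**Step 9 (key step)**
Reactants: **12**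
Product: **13** methyl (2Z)-2-{(3E)-... chromene ester: (R)-2-methyl-2-[chain]-8-methyl-6-pivaloyloxy-2H-chromene (full SMILES in compound list)
Conditions: MeMgBr (2.2 equiv), CuBr·SMe2 (10 mol %), Josiphos-type ligand (12 mol %, one antipode), MTBE/CH2Cl2, –78 °C, 3 h
Reagents that add atoms: methylmagnesium bromide, C[Mg]Br
Why: Proposed new method: a chiral [L*Cu–Me] species, formed by transmetalation, delivers methyl to one enantioface of the planar benzopyrylium at the most electrophilic C2, which destroys the pyrylium aromaticity, builds the quaternary O-bearing (R)-centre directly and leaves the benzenoid ring intact; the closest known reaction types are Cu/Josiphos asymmetric Grignard additions to activated heteroaromatic cations (N-acylpyridinium/quinolinium) and Grignard addition to flavylium salts to give 2H-chromenes, with low temperature and non-basic Cu–Me limiting α-deprotonation of the 2-CH2 group.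

**Step 10**
Reactants: **13**
Product: **14** (R)-sargachromenol
Conditions: LiOH·H2O, THF/MeOH/H2O, 45 °C, 16 h; then citric acid to pH 3–4
Reagents that add atoms: water (hydroxide), O
Why: Saponification cleaves the aryl pivalate and the methyl ester together without touching C2 (no bond to the stereocentre is involved) or the alkenes, so the Z-acrylate geometry and the (R)-centre are retained.

## Final checks

- **Structure match:** the chromene has 6-OH, 8-Me and a C3=C4 cis alkene. C2 carries Me and the chain CH2CH2CH=C(Me)CH2CH2CH=C(CO2H)CH2CH2CH=CMe2, with the E-trisubstituted alkene and the acid cis to the CH2 that leads to the chromene. C2 is [C@] with the same neighbour order as the target SMILES, which I confirmed is (R). Target formula C27H38O3.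
- **Carbon and atom accounting:** the ketone carbonyl C10 of **10** becomes C2 of the chromene, and its CH3 becomes C3 of the ring via the aldol step.
- **Stereocentre and protecting groups:** the only stereocentre is set in step 9 and is not touched in step 10, and the pivalate and methyl ester are removed together in step 10.

## Compound list

1 | 2-methylbenzene-1,4-diol | Cc1cc(O)ccc1O | starting material
2 | 4-hydroxy-3-methylphenyl pivalate | Cc1cc(OC(=O)C(C)(C)C)ccc1O | intermediate
3 | 3-formyl-4-hydroxy-5-methylphenyl pivalate | Cc1cc(OC(=O)C(C)(C)C)cc(C=O)c1O | intermediate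
4 | (E)-geranylacetone | CC(C)=CCC/C(C)=C/CCC(C)=O | starting material
5 | (E)-9,10-epoxy-6,10-dimethylundec-5-en-2-one | CC1(C)OC1CC/C(C)=C/CCC(C)=O | intermediate
6 | (E)-4-methyl-8-oxonon-4-enal | O=CCC/C(C)=C/CCC(C)=O | intermediate
7 | methyl P,P-bis(2,2,2-trifluoroethyl)phosphonoacetate | COC(=O)CP(=O)(OCC(F)(F)F)OCC(F)(F)F | starting material
8 | 5-bromo-2-methylpent-2-ene | CC(C)=CCCBr | starting material
9 | methyl 2-[bis(trifluoroethoxy)phosphoryl]-6-methylhept-5-enoate | COC(=O)C(CCC=C(C)C)P(=O)(OCC(F)(F)F)OCC(F)(F)F | intermediate
10 | methyl (2Z,6E)-6-methyl-2-(4-methylpent-3-enyl)-10-oxoundeca-2,6-dienoate | CC(C)=CCC/C(=C/CC/C(C)=C/CCC(C)=O)C(=O)OC | intermediate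
11 | (E)-o-hydroxyenone from 3 + 10 | CC(C)=CCC/C(=C/CC/C(C)=C/CCC(=O)/C=C/c1cc(OC(=O)C(C)(C)C)cc(C)c1O)C(=O)OC | intermediate
12 | benzopyrylium tetrafluoroborate | CC(C)=CCC/C(=C/CC/C(C)=C/CCc1ccc2cc(OC(=O)C(C)(C)C)cc(C)c2[o+]1)C(=O)OC.F[B-](F)(F)F | intermediate
13 | (R)-chromene pivalate methyl ester | CC(C)=CCC/C(=C/CC/C(C)=C/CC[C@]1(C)C=Cc2cc(OC(=O)C(C)(C)C)cc(C)c2O1)C(=O)OC | intermediate
14 | (R)-sargachromenol | CC(C)=CCC/C(=C/CC/C(C)=C/CC[C@]1(C)C=Cc2cc(O)cc(C)c2O1)C(=O)O | target

Reagents used but not numbered: PivCl, paraformaldehyde, NBS, H5IO6, MeMgBr, HBF4·OEt2, LiOH.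

## Totals

Total steps: 10. Longest linear sequence: 7 (4 → 5 → 6 → 10 → 11 → 12 → 13 → 14, counting steps 3, 4, 6, 7, 8, 9, 10).

## Three steps most likely to fail

1. **Step 9 (asymmetric methyl addition):** possible α-deprotonation of the 2-CH2 group, C4 attack (4H-chromene), or low ee.
   Fallback: make racemic **13** by a different route (MeMgBr 1,2-addition to enone **11**, then acid cyclisation of the o-hydroxyphenyl tertiary allylic alcohol) and resolve by preparative chiral-phase HPLC. Alternatively, use Cu-catalysed asymmetric conjugate addition of the chain Grignard to 2-methylchromone, then reduce and dehydrate.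
2. **Step 8 (HBF4 cyclodehydration):** the prenyl and trisubstituted alkenes may protonate and cyclise or isomerise.
   Fallback: form the benzopyrylium and do the Me addition on the geranylacetone-derived ketone **4** (no ester), then add the acid-bearing terminus at the chromene stage by terminal-alkene cleavage and HWE.
3. **Step 6 (Z-selective HWE):** Z:E selectivity for aliphatic aldehydes with α-alkyl phosphonates may be modest.
   Fallback: Peterson olefination of **6** with the α-silyl ester anion, separating the diastereomeric β-hydroxysilanes and eliminating them stereodivergently (acid anti versus base syn) to set the geometry.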